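**Retrosynthetic overview**
- The target comes from the (2S)-tetra-MOM flavanone by one acidic removal of four MOM groups.
- The C2–aryl bond and the only stereocentre come from a Rh-catalysed enantioselective 1,4-addition of a B-ring arylboronic acid to 6-geranyl-5,7-bis(methoxymethoxy)chromone; the γ-pyrone loses its aromaticity in this step.
- The chromone comes from C6-geranylation of 5,7-dihydroxychromone (bis-phenoxide plus geranyl bromide), itself made from 2,4,6-trihydroxyacetophenone and triethyl orthoformate.
- The boronic acid comes from sterically directed Ir C–H borylation of bis-MOM-protected 3-methoxycatechol.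
- Ring order: the A ring is bought, the pyranone ring is closed first (step 1), the B ring is attached intact in the key step, and no ring is formed afterwards.

Assumption: the (S)-ligand in step 6 is taken to give the 2S product; if a pilot run gives 2R, the (R)-ligand is used and nothing else changes.

**Step 1**
Reactants: 1 2,4,6-trihydroxyacetophenone
Product: 3 5,7-dihydroxy-4H-chromen-4-one, via 4-ethoxy-5,7-dihydroxychromenylium perchlorate 2 (not isolated)
Conditions: HC(OEt)3, 70 % HClO4, 0 °C → rt; then H2O, 90 °C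
Reagents that add atoms: triethyl orthoformate CCOC(OCC)OCC; water O
Why: Orthoformate/perchloric acid benzopyrylium annulation, in which the diethoxycarbenium ion C-formylates the acetyl enol, an ortho phenol closes to the 4-ethoxybenzopyrylium salt and hot water hydrolyses it to the γ-pyrone; the ketone is symmetric, so either ortho-OH gives the same product and no stereocentre is formed.

**Step 2**
Reactants: 3 5,7-dihydroxy-4H-chromen-4-one; 4 geranyl bromide, (2E)-1-bromo-3,7-dimethylocta-2,6-diene
Product: 5 6-[(2E)-3,7-dimethylocta-2,6-dien-1-yl]-5,7-dihydroxy-4H-chromen-4-one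
Conditions: 10 % aq. KOH (2.2 equiv), 4 (1.0 equiv) added slowly, 0 °C → rt, 16 h; 1 M HCl to pH 4; SiO2
Reagents that add atoms: none
Why: Nuclear C-alkylation of the bis-phenoxide by SN2 on the allylic bromide (the E-alkene is kept), where water favours C- over O-attack and C6, flanked by O5 and O7, is more nucleophilic than C8 because O1 is tied up in the vinylogous ester of the pyrone, as in the 6-selective nuclear prenylation and methylation of 5,7-dihydroxychromones and flavones; about 30 % is expected after removing the 8-C isomer and the 7-O-ether, with the position confirmed by HMBC from the chelated 5-OH.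

**Step 3**
Reactants: 5 6-[(2E)-3,7-dimethylocta-2,6-dien-1-yl]-5,7-dihydroxy-4H-chromen-4-one
Product: 6 6-[(2E)-3,7-dimethylocta-2,6-dien-1-yl]-5,7-bis(methoxymethoxy)-4H-chromen-4-one
Conditions: NaH (3 equiv), MOMCl (3 equiv), DMF, 0 °C → rt
Reagents that add atoms: chloromethyl methyl ether COCCl
Why: Williamson-type MOM etherification of both phenoxides, with NaH needed for the chelated 5-OH; capping O5 removes an acetylacetonate-like O,O-chelating site that would tie up rhodium in step 6, and capping O7 prevents an unreactive vinylogous carboxylate.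

**Step 4**
Reactants: 7 3-methoxycatechol, 3-methoxybenzene-1,2-diol
Product: 8 1-methoxy-2,3-bis(methoxymethoxy)benzene
Conditions: NaH (2.5 equiv), MOMCl (2.5 equiv), DMF, 0 °C → rt, N2
Reagents that add atoms: chloromethyl methyl ether COCCl
Why: Williamson-type MOM etherification; MOM survives the iridium, periodate and aqueous rhodium steps and leaves in a single acidic operation at the end.

**Step 5**
Reactants: 8 1-methoxy-2,3-bis(methoxymethoxy)benzene
Product: 10 [3-methoxy-4,5-bis(methoxymethoxy)phenyl]boronic acid, via aryl pinacol boronate 9 (not isolated)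
Conditions: [Ir(OMe)(cod)]2 (1.5 mol %), dtbpy (3 mol %), B2pin2 (1.0 equiv), THF, 80 °C; then NaIO4, NH4OAc, acetone/H2O, rt
Reagents that add atoms: bis(pinacolato)diboron CC1(C)OB(OC1(C)C)B1OC(C)(C)C(C)(C)O1; water O
Why: Iridium-catalysed sterically controlled arene C–H borylation, in which C5 is the only C–H without an ortho substituent in this 1,2,3-trisubstituted arene, followed by buffered periodate cleavage of the pinacol ester, which leaves the MOM acetals intact.

**Step 6 (key step)**
Reactants: 6 6-[(2E)-3,7-dimethylocta-2,6-dien-1-yl]-5,7-bis(methoxymethoxy)-4H-chromen-4-one; 10 [3-methoxy-4,5-bis(methoxymethoxy)phenyl]boronic acid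
Product: 11 (2S)-6-[(2E)-3,7-dimethylocta-2,6-dien-1-yl]-2-[3-methoxy-4,5-bis(methoxymethoxy)phenyl]-5,7-bis(methoxymethoxy)-2,3-dihydro-4H-chromen-4-one
Conditions: 10 (2.5 equiv), [Rh(OH)(cod)]2 (3 mol %), (S)-MeO-F12-BIPHEP (6.6 mol %, pre-mixed at 50 °C), toluene/H2O 10:1, 35 °C, Ar
Reagents that add atoms: none
Why: Hayashi–Miyaura rhodium-catalysed asymmetric 1,4-addition, in which the aryl–Rh(I) species inserts the C2=C3 bond of the γ-pyrone (which thereby loses its aromaticity) on the enantioface chosen by the chiral bisphosphine so that C2 is formed as S under catalyst control, and water protonates the rhodium enolate at C3; the electron-poor ligand and base-free medium suppress 1,2-addition and retro-oxa-Michael ring opening, and the isolated trisubstituted alkenes do not insert.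

**Step 7**
Reactants: 11 (2S)-tetra-MOM flavanone
Product: 12 (2S)-2-(3,4-dihydroxy-5-methoxyphenyl)-6-[(2E)-3,7-dimethylocta-2,6-dien-1-yl]-5,7-dihydroxy-2,3-dihydro-4H-chromen-4-one
Conditions: 3 M aq. HCl/MeOH (1:5), degassed, 40 °C, Ar
Reagents that add atoms: none
Why: Acid-catalysed acetal exchange of the four MOM ethers with methanol; the mild temperature and degassed medium limit chroman formation from the geranyl chain and catechol oxidation, and C2 is not touched because flavanone racemisation is a base-mediated retro-oxa-Michael process.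

**Compound list**
1 | 2,4,6-trihydroxyacetophenone | CC(=O)c1c(O)cc(O)cc1O | starting material
2 | 4-ethoxy-5,7-dihydroxychromenylium perchlorate | CCOc1cc[o+]c2cc(O)cc(O)c12.[O-]Cl(=O)(=O)=O | intermediate
3 | 5,7-dihydroxy-4H-chromen-4-one | O=c1ccoc2cc(O)cc(O)c12 | intermediate
4 | geranyl bromide, (2E)-1-bromo-3,7-dimethylocta-2,6-diene | BrC/C=C(\C)CCC=C(C)C | starting material
5 | 6-[(2E)-3,7-dimethylocta-2,6-dien-1-yl]-5,7-dihydroxy-4H-chromen-4-one | O=c1ccoc2cc(O)c(C/C=C(\C)CCC=C(C)C)c(O)c12 | intermediate
6 | 6-[(2E)-3,7-dimethylocta-2,6-dien-1-yl]-5,7-bis(methoxymethoxy)-4H-chromen-4-one | O=c1ccoc2cc(OCOC)c(C/C=C(\C)CCC=C(C)C)c(OCOC)c12 | intermediate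
7 | 3-methoxycatechol (3-methoxybenzene-1,2-diol) | COc1cccc(O)c1O | starting material
8 | 1-methoxy-2,3-bis(methoxymethoxy)benzene | COc1cccc(OCOC)c1OCOC | intermediate
9 | 2-[3-methoxy-4,5-bis(methoxymethoxy)phenyl]-4,4,5,5-tetramethyl-1,3,2-dioxaborolane | COc1cc(B2OC(C)(C)C(C)(C)O2)cc(OCOC)c1OCOC | intermediate
10 | [3-methoxy-4,5-bis(methoxymethoxy)phenyl]boronic acid | COc1cc(B(O)O)cc(OCOC)c1OCOC | intermediate
11 | (2S)-6-[(2E)-3,7-dimethylocta-2,6-dien-1-yl]-2-[3-methoxy-4,5-bis(methoxymethoxy)phenyl]-5,7-bis(methoxymethoxy)-2,3-dihydro-4H-chromen-4-one | COc1cc([C@@H]2CC(=O)c3c(cc(OCOC)c(C/C=C(\C)CCC=C(C)C)c3OCOC)O2)cc(OCOC)c1OCOC | intermediate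
12 | (2S)-2-(3,4-dihydroxy-5-methoxyphenyl)-6-[(2E)-3,7-dimethylocta-2,6-dien-1-yl]-5,7-dihydroxy-2,3-dihydro-4H-chromen-4-one | COc1cc([C@@H]2CC(=O)c3c(cc(O)c(C/C=C(\C)CCC=C(C)C)c3O)O2)cc(O)c1O | target

**Step count**
Total steps: 7. Longest linear sequence: 5 (steps 1, 2, 3, 6, 7); steps 4 and 5 are the convergent B-ring branch.

**Steps most likely to fail and fallbacks**

Step 2 (C- versus O-alkylation, and 6- versus 8-selectivity). If too little 5 is obtained, the fallback sets out again from 3 and fixes the position by halogenation instead of by phenoxide reactivity. Selective 7-O-protection (MOMCl, K2CO3, acetone; the chelated 5-OH does not react) gives 5-hydroxy-7-(methoxymethoxy)-4H-chromen-4-one F1. Iodination ortho to the free chelated phenol (BnMe3N·ICl2, CaCO3, CH2Cl2/MeOH) gives 5-hydroxy-6-iodo-7-(methoxymethoxy)-4H-chromen-4-one F2. NaH/MOMCl then gives 6-iodo-5,7-bis(methoxymethoxy)-4H-chromen-4-one F3. An α-selective Suzuki–Miyaura coupling (Pd/biarylphosphine, K3PO4, THF/H2O) with (E)-geranylboronic acid pinacol ester F4, made from 4 and B2pin2 under Pd(0) catalysis, delivers 6, where the route is rejoined; 5 is bypassed.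

Step 6 (an electron-rich 5,7-dialkoxychromone is a sluggish acceptor and the ee is untested on this substrate). The fallback sets out from 6 and 10, gives up catalyst control and separates the enantiomers instead. A cationic Pd(II)/2,2′-bipyridine catalyst (Pd(OCOCF3)2, bpy, aqueous dichloroethane, 60 °C; no free phenol is present, so no Wacker-type cyclisation) adds the aryl group without facial selectivity to give the racemic tetra-MOM flavanone F5. Preparative SFC on an amylose carbamate phase delivers 11, where the route is rejoined, and the (2R)-tetra-MOM flavanone F6 is set aside.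

Step 7 (protic acid next to a geranyl chain flanked by two phenols, and a para-hydroxybenzylic ether at C2). The fallback sets out from 11 and avoids Brønsted acid by transprotection. TMSOTf/2,2′-bipyridyl (CH2Cl2, 0 °C) converts the aryl MOM ethers into aryl trimethylsilyl ethers through N-(methoxymethyl)bipyridinium salts, giving the tetrakis(trimethylsilyl) ether of the target F7. Water at pH 7 (rt) hydrolyses it to 12.

**Further compounds**
F1 | step 2 | 5-hydroxy-7-(methoxymethoxy)-4H-chromen-4-one | O=c1ccoc2cc(OCOC)cc(O)c12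
F2 | step 2 | 5-hydroxy-6-iodo-7-(methoxymethoxy)-4H-chromen-4-one | O=c1ccoc2cc(OCOC)c(I)c(O)c12
F3 | step 2 | 6-iodo-5,7-bis(methoxymethoxy)-4H-chromen-4-one | O=c1ccoc2cc(OCOC)c(I)c(OCOC)c12
F4 | step 2 | 2-[(2E)-3,7-dimethylocta-2,6-dien-1-yl]-4,4,5,5-tetramethyl-1,3,2-dioxaborolane | CC(C)=CCC/C(C)=C/CB1OC(C)(C)C(C)(C)O1
F5 | step 6 | racemic 6-[(2E)-3,7-dimethylocta-2,6-dien-1-yl]-2-[3-methoxy-4,5-bis(methoxymethoxy)phenyl]-5,7-bis(methoxymethoxy)-2,3-dihydro-4H-chromen-4-one | COc1cc(C2CC(=O)c3c(cc(OCOC)c(C/C=C(\C)CCC=C(C)C)c3OCOC)O2)cc(OCOC)c1OCOC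
F6 | step 6 | (2R)-6-[(2E)-3,7-dimethylocta-2,6-dien-1-yl]-2-[3-methoxy-4,5-bis(methoxymethoxy)phenyl]-5,7-bis(methoxymethoxy)-2,3-dihydro-4H-chromen-4-one | COc1cc([C@H]2CC(=O)c3c(cc(OCOC)c(C/C=C(\C)CCC=C(C)C)c3OCOC)O2)cc(OCOC)c1OCOC
F7 | step 7 | (2S)-6-[(2E)-3,7-dimethylocta-2,6-dien-1-yl]-2-[3-methoxy-4,5-bis(trimethylsilyloxy)phenyl]-5,7-bis(trimethylsilyloxy)-2,3-dihydro-4H-chromen-4-one | COc1cc([C@@H]2CC(=O)c3c(cc(O[Si](C)(C)C)c(C/C=C(\C)CCC=C(C)C)c3O[Si](C)(C)C)O2)cc(O[Si](C)(C)C)c1O[Si](C)(C)C
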